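Retrosynthesis: the C9–O ester bond is cut first (salicylate last); the C4 methyl (C14) is traced back to a formyl group; the C1=C2 olefin is reconnected as a C14–C1 σ-bond with a leaving group on C2 (Grob fragmentation read backwards).
Enabling feature: in the seven-membered ring C1(Me)=C2–C3–C4–C8–C9(O)–C10 the carbon C14 on C4 is 1,4-related to C1; a C14–C1 bond gives a bicyclo[3.2.1]octane (bridges C14; C2–C3; C10–C9–C8) whose six-membered ring C14–C1–C10–C9–C8–C4 is cis-fused to the cyclopentane C4–C5–C6–C7–C8.
Further cuts: C1–C2 (aldol), C7–isopropyl (carbonyl addition), C4–C14 plus C8–C9 (Diels–Alder), C4–C3 (allyl Grignard addition to a vinylogous ester).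
Forward ring order: cyclopentenone (bought ring) → cyclohexene by Diels–Alder (cis-hydrindane) → bridging cyclopentane by reductive aldol (bicyclo[3.2.1]octane) → cycloheptene released by cutting the C14–C1 bridge.
Stereochemistry: C4/C8 from the suprafacial cycloaddition; C9 from the endo rule then Mitsunobu inversion; C7 from addition to the convex face; the transient C2 centre from exo-face hydride delivery; the trans ring fusion follows because C14 (not C3) was the hydrindane ring member; absolute configuration by resolution of the racemic cycloadduct on a chiral stationary phase.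

Key step: step 13

Remark: the labels C1–C10 and C14 used below are those of the target (seven-membered ring C1(Me)=C2–C3–C4–C8–C9–C10, five-membered ring C4–C5–C6–C7–C8, C14 on C4); the racemate 7 is written as the pair of its enantiomers.
Remark: the C14 carbinol configuration drawn for 20 and 21 assumes hydride attack from the side of the two-carbon bridge; this centre is destroyed in step 13.

Step 1
Reactants: 1 3-ethoxycyclopent-2-en-1-one; 2 allylmagnesium bromide
Product: 4 3-allylcyclopent-2-en-1-one, via bromomagnesium alkoxide 3 (not isolated)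
Conditions: 2 (1.2 equiv), THF, 0 °C; then 1 M HCl, 0 °C → rt
Reagents that add atoms: water (SMILES O)
Why: Stork–Danheiser sequence: 1,2-addition of the Grignard reagent to the vinylogous ester followed by acid-promoted loss of water and hydrolysis of the ethoxy-stabilised allyl cation should give the transposed 3-substituted enone; no stereocentre is formed.

Step 2
Reactants: 5 3-methylbut-2-enal
Product: 6 (E)-1-(tert-butyldimethylsilyloxy)-3-methylbuta-1,3-diene
Conditions: TBSOTf, Et3N, Et2O, 0 °C → rt
Reagents that add atoms: tert-butyldimethylsilyl trifluoromethanesulfonate (SMILES CC(C)(C)[Si](C)(C)OS(=O)(=O)C(F)(F)F)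
Why: Soft enolisation (O-silylation of the enal, then γ-deprotonation by the amine) should give the silyl dienol ether, with the (E)-enol ether favoured on steric grounds.

Step 3
Reactants: 4 3-allylcyclopent-2-en-1-one; 6 (E)-1-(tert-butyldimethylsilyloxy)-3-methylbuta-1,3-diene
Product: 7 racemic (3aR*,7R*,7aS*)-3a-allyl-7-(tert-butyldimethylsilyloxy)-5-methyl-2,3,3a,4,7,7a-hexahydro-1H-inden-1-one
Conditions: AlBr3/AlMe3 (10:1; 0.2 equiv AlBr3), 6 (2 equiv), toluene/CH2Cl2, −5 °C → rt; pyridine quench
Reagents that add atoms: none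
Why: Lewis-acid-catalysed Diels–Alder reaction of a β-substituted cycloalkenone with a silyloxy diene: the unsubstituted, most nucleophilic diene terminus (C14) should bond to the β-carbon C4 and the oxygenated terminus (C9) to C8; suprafacial addition gives the cis ring fusion (allyl cis to H8) and the endo rule places the C9 silyloxy group cis to the C8–C7 bond.

Step 4
Reactants: 7 racemic cycloadduct
Product: 8 (3aR,7R,7aS)-3a-allyl-7-(tert-butyldimethylsilyloxy)-5-methyl-2,3,3a,4,7,7a-hexahydro-1H-inden-1-one
Conditions: preparative SFC on amylose tris(3,5-dimethylphenylcarbamate), CO2/i-PrOH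
Reagents that add atoms: none
Why: Chromatographic resolution on a chiral stationary phase should separate the enantiomers without touching a bond; the (3aR,7R,7aS)-enantiomer is kept, and its assignment is to be confirmed by X-ray analysis of the benzoate 12 and by comparing the rotation of 24 with the natural diol.

Step 5
Reactants: 8 resolved cycloadduct; 9 isopropylmagnesium chloride
Product: 11 (1R,3aR,7R,7aS)-3a-allyl-5-methyl-1-(propan-2-yl)-2,3,3a,4,7,7a-hexahydro-1H-indene-1,7-diol, via C7 carbinol silyl ether 10 (not isolated)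
Conditions: 9, CeCl3, THF, −78 → 0 °C; then n-Bu4NF, THF, rt
Reagents that add atoms: none
Why: 1,2-Addition of the weakly basic organocerium reagent should outrun enolisation and β-elimination of the β-silyloxy ketone; attack on the convex face of the cis-hydrindanone, anti to the C8–C9 bond, sets C7 (hydroxyl cis to the six-membered ring, isopropyl cis to H8), and fluoride then cleaves the silyl ether.

Step 6
Reactants: 11 diol
Product: 12 (1R,3aR,7S,7aS)-3a-allyl-1-hydroxy-5-methyl-1-(propan-2-yl)-2,3,3a,4,7,7a-hexahydro-1H-inden-7-yl benzoate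
Conditions: PhCO2H, PPh3, DIAD, THF, 0 °C → rt
Reagents that add atoms: benzoic acid (SMILES OC(=O)c1ccccc1)
Why: Mitsunobu esterification is an SN2 displacement of the oxyphosphonium group, so the secondary allylic C9 centre should be inverted (oxygen now cis to H8) by benzoate entering on the open convex face, while the tertiary C7 alcohol stays inert.

Step 7
Reactants: 12 benzoate
Product: 14 (1R,3aS,7S,7aS)-3a-allyl-1-hydroxy-5-methyl-4-oxo-1-(propan-2-yl)-2,3,3a,4,7,7a-hexahydro-1H-inden-7-yl benzoate, via C14 allylic alcohol 13 (not isolated)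
Conditions: SeO2 (0.5 equiv), t-BuOOH, CH2Cl2, rt; then Dess–Martin periodinane, NaHCO3, CH2Cl2, rt
Reagents that add atoms: selenium dioxide (SMILES O=[Se]=O) as oxygen carrier, regenerated by tert-butyl hydroperoxide (SMILES CC(C)(C)OO)
Why: Selenium dioxide allylic hydroxylation (Riley oxidation: ene reaction then 2,3-sigmatropic shift) is expected at the ring methylene on the more substituted olefin terminus, which is C14 because C9 is already oxygenated; Dess–Martin oxidation then converges both alcohol epimers on the enone.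

Step 8
Reactants: 14 enone
Product: 16 (1R,3aS,7S,7aS)-1-hydroxy-5-methyl-4-oxo-3a-(2-oxoethyl)-1-(propan-2-yl)-2,3,3a,4,7,7a-hexahydro-1H-inden-7-yl benzoate, via secondary ozonide 15 (not isolated)
Conditions: O3, CH2Cl2, −78 °C (Sudan red end point); then PPh3, −78 °C → rt
Reagents that add atoms: ozone (SMILES [O-][O+]=O)
Why: Ozonolysis with reductive work-up should cleave only the electron-rich monosubstituted olefin, because the conjugated enone double bond reacts with ozone far more slowly.

Step 9
Reactants: 16 enone aldehyde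
Product: 18 bridged ketol (C14 ketone; C2 hydroxyl syn to the C14 bridge), via (Ph3P)Cu enolate 17 (not isolated)
Conditions: [(Ph3P)CuH]6 (0.5 equiv), toluene/THF, −40 → 0 °C; aq NH4Cl
Reagents that add atoms: none
Why: Reductive aldol cyclisation: conjugate hydride transfer to C10 gives the copper enolate, whose only nucleophilic carbon C1 should add to the C2 aldehyde held above it by the angular chain; the tether fixes the configuration of C1, and the chelated transition state is expected to place the C2 hydroxyl syn to the C14 carbonyl (a centre that steps 10 and 11 reset).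

Step 10
Reactants: 18 bridged ketol
Product: 19 bridged 1,3-diketone (C2 and C14 carbonyls)
Conditions: Dess–Martin periodinane, NaHCO3, CH2Cl2, 0 °C → rt
Reagents that add atoms: none
Why: Dess–Martin oxidation of the secondary alcohol erases the C2 configuration from the aldol step; the 1,3-diketone should be stable because the quaternary C1 between the carbonyls cannot enolise.

Step 11
Reactants: 19 bridged diketone
Product: 20 bridged diol (C2 hydroxyl endo; anti to the C14 bridge)
Conditions: NaBH4, MeOH/CH2Cl2, −20 → 0 °C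
Reagents that add atoms: none
Why: Borohydride reduction of both ketones: C2 should be attacked on its exo face because the endo face is closed by the three-carbon bridge and the C9 ester, so its hydroxyl ends endo; C14 should be attacked from the side of the two-carbon bridge, away from the axial C8–C7 bond.

Step 12
Reactants: 20 bridged diol
Product: 21 C2 mesylate of the bridged diol
Conditions: MsCl (1.2 equiv), Et3N, CH2Cl2, −20 °C
Reagents that add atoms: methanesulfonyl chloride (SMILES CS(=O)(=O)Cl)
Why: Sulfonylation through sulfene should select the C2 alcohol, which has one quaternary neighbour, over the C14 alcohol between two quaternary carbons and the tertiary C7 alcohol.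

Step 13
Reactants: 21 C2 mesylate
Product: 22 (3R,3aS,4S,8aS)-8a-formyl-3-hydroxy-6-methyl-3-(propan-2-yl)-1,2,3,3a,4,5,8,8a-octahydroazulen-4-yl benzoate
Conditions: KOtBu (2.5 equiv), THF, 0 °C → rt
Reagents that add atoms: none
Why: tert-Butoxide deprotonates the C14 hydroxyl; the alkoxide electrons form the formyl C=O, the C14–C1 σ-bond becomes the C1=C2 π-bond and mesylate leaves C2 in one concerted step. The closest known reaction type is the Grob (Wharton-type) fragmentation of cyclic 1,3-diol monosulfonates to medium-ring olefins. No ring is closed by bond formation: the seven-membered ring C1–C2–C3–C4–C8–C9–C10 is already the perimeter of the bicycle and is set free when the one-carbon bridge is cut. No stereocentre is created and C4, C7, C8 and C9 are untouched; since C14 and not C3 was the ring member of the cis-hydrindane, the formyl group ends trans to H8, so the hydroazulene is trans-fused. The step needs the C14–C1 bond antiperiplanar to the C2–O bond, which the endo mesylate from step 11 secures in the rigid five-membered ring of the bicycle; the olefin can only form between C1 and C2, the C14 alkoxide points away from C2 and cannot close an oxetane, and the tertiary C7 alkoxide has no leaving group to fragment onto.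

Step 14
Reactants: 22 formyl hydroazulene benzoate
Product: 24 (3R,3aS,4S,8aR)-6,8a-dimethyl-3-(propan-2-yl)-1,2,3,3a,4,5,8,8a-octahydroazulene-3,4-diol, via hydrazone 23 (not isolated)
Conditions: N2H4·H2O, KOH, diethylene glycol, 130 °C; then 200 °C with removal of water
Reagents that add atoms: none
Why: Wolff–Kishner reduction (Huang-Minlon procedure) of the non-enolisable aldehyde through its hydrazone should give the angular methyl group, and the hot alkaline medium also cleaves the benzoate to free the C9 alcohol.

Step 15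
Reactants: 24 diol; 25 2-(acetyloxy)benzoyl chloride
Product: 26 (3R,3aS,4S,8aR)-3-hydroxy-6,8a-dimethyl-3-(propan-2-yl)-1,2,3,3a,4,5,8,8a-octahydroazulen-4-yl 2-(acetyloxy)benzoate
Conditions: 25 (1.5 equiv), pyridine, DMAP (cat.), CH2Cl2, 0 °C → rt
Reagents that add atoms: none
Why: DMAP-catalysed acylation should take place only at the secondary C9 alcohol because the C7 alcohol is tertiary; the phenol is masked as its acetate so that the acid chloride cannot acylate itself.

Step 16
Reactants: 26 acetylsalicylate
Product: 27 (3R,3aS,4S,8aR)-3-hydroxy-6,8a-dimethyl-3-(propan-2-yl)-1,2,3,3a,4,5,8,8a-octahydroazulen-4-yl 2-hydroxybenzoate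
Conditions: K2CO3, MeOH, 0 °C
Reagents that add atoms: none
Why: Mild methanolysis should cleave the aryl acetate selectively, since the hindered secondary salicylate is a far poorer acyl donor and is further deactivated once its phenoxide forms.

Compound list
1 | 3-ethoxycyclopent-2-en-1-one | CCOC1=CC(=O)CC1 | starting material
2 | allylmagnesium bromide | C=CC[Mg]Br | starting material
3 | bromomagnesium 1-allyl-3-ethoxycyclopent-2-en-1-olate | CCOC1=CC(CC=C)(O[Mg]Br)CC1 | intermediate (not isolated)
4 | 3-allylcyclopent-2-en-1-one | C=CCC1=CC(=O)CC1 | intermediate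
5 | 3-methylbut-2-enal | CC(C)=CC=O | starting material
6 | (E)-1-(tert-butyldimethylsilyloxy)-3-methylbuta-1,3-diene | C=C(C)/C=C/O[Si](C)(C)C(C)(C)C | intermediate
7 | racemic (3aR*,7R*,7aS*)-3a-allyl-7-(tert-butyldimethylsilyloxy)-5-methyl-2,3,3a,4,7,7a-hexahydro-1H-inden-1-one (cis-fused; silyloxy group cis to the C8–C7 bond) | C=CC[C@]12CC(C)=C[C@@H](O[Si](C)(C)C(C)(C)C)[C@H]1C(=O)CC2.C=CC[C@@]12CC(C)=C[C@H](O[Si](C)(C)C(C)(C)C)[C@@H]1C(=O)CC2 | intermediate
8 | (3aR,7R,7aS)-3a-allyl-7-(tert-butyldimethylsilyloxy)-5-methyl-2,3,3a,4,7,7a-hexahydro-1H-inden-1-one | C=CC[C@]12CC(C)=C[C@@H](O[Si](C)(C)C(C)(C)C)[C@H]1C(=O)CC2 | intermediate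
9 | isopropylmagnesium chloride | CC(C)[Mg]Cl | starting material
10 | (1R,3aR,7R,7aS)-3a-allyl-7-(tert-butyldimethylsilyloxy)-5-methyl-1-(propan-2-yl)-2,3,3a,4,7,7a-hexahydro-1H-inden-1-ol | C=CC[C@]12CC(C)=C[C@@H](O[Si](C)(C)C(C)(C)C)[C@H]1[C@](O)(C(C)C)CC2 | intermediate (not isolated)
11 | (1R,3aR,7R,7aS)-3a-allyl-5-methyl-1-(propan-2-yl)-2,3,3a,4,7,7a-hexahydro-1H-indene-1,7-diol | C=CC[C@]12CC(C)=C[C@@H](O)[C@H]1[C@](O)(C(C)C)CC2 | intermediate
12 | (1R,3aR,7S,7aS)-3a-allyl-1-hydroxy-5-methyl-1-(propan-2-yl)-2,3,3a,4,7,7a-hexahydro-1H-inden-7-yl benzoate | C=CC[C@]12CC(C)=C[C@H](OC(=O)c3ccccc3)[C@H]1[C@](O)(C(C)C)CC2 | intermediate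
13 | (1R,3aS,7S,7aS)-3a-allyl-1,4-dihydroxy-5-methyl-1-(propan-2-yl)-2,3,3a,4,7,7a-hexahydro-1H-inden-7-yl benzoate (both C14 epimers) | C=CC[C@]12C(O)C(C)=C[C@H](OC(=O)c3ccccc3)[C@H]1[C@](O)(C(C)C)CC2 | intermediate (not isolated)
14 | (1R,3aS,7S,7aS)-3a-allyl-1-hydroxy-5-methyl-4-oxo-1-(propan-2-yl)-2,3,3a,4,7,7a-hexahydro-1H-inden-7-yl benzoate | C=CC[C@]12C(=O)C(C)=C[C@H](OC(=O)c3ccccc3)[C@H]1[C@](O)(C(C)C)CC2 | intermediate
15 | secondary ozonide of 14 (1,2,4-trioxolane in place of the terminal olefin; ozonide carbon unassigned) | C1OC(C[C@]23C(=O)C(C)=C[C@H](OC(=O)c4ccccc4)[C@H]2[C@](O)(C(C)C)CC3)OO1 | intermediate (not isolated)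
16 | (1R,3aS,7S,7aS)-1-hydroxy-5-methyl-4-oxo-3a-(2-oxoethyl)-1-(propan-2-yl)-2,3,3a,4,7,7a-hexahydro-1H-inden-7-yl benzoate | O=CC[C@]12C(=O)C(C)=C[C@H](OC(=O)c3ccccc3)[C@H]1[C@](O)(C(C)C)CC2 | intermediate
17 | (Ph3P)Cu enolate of the C14 ketone of 16 with C1 as enolate carbon (phosphine omitted in the SMILES) | O=CC[C@]12C(O[Cu])=C(C)C[C@H](OC(=O)c3ccccc3)[C@H]1[C@](O)(C(C)C)CC2 | intermediate (not isolated)
18 | 4,9-dihydroxy-8-methyl-11-oxo-4-(propan-2-yl)tricyclo[6.2.1.0(1,5)]undecan-6-yl benzoate (bicyclo[3.2.1]octan-8-one fused to the cyclopentane; C2 hydroxyl exo, syn to the C14 bridge) | C[C@]12[C@H](O)C[C@@]3(C1=O)CC[C@@](O)(C(C)C)[C@@H]3[C@@H](OC(=O)c4ccccc4)C2 | intermediate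
19 | 4-hydroxy-8-methyl-9,11-dioxo-4-(propan-2-yl)tricyclo[6.2.1.0(1,5)]undecan-6-yl benzoate | C[C@]12C(=O)C[C@@]3(C1=O)CC[C@@](O)(C(C)C)[C@@H]3[C@@H](OC(=O)c4ccccc4)C2 | intermediate
20 | 4,9,11-trihydroxy-8-methyl-4-(propan-2-yl)tricyclo[6.2.1.0(1,5)]undecan-6-yl benzoate (C2 hydroxyl endo, anti to the C14 bridge; C14 hydroxyl toward the three-carbon bridge) | C[C@]12[C@@H](O)C[C@@]3([C@H]1O)CC[C@@](O)(C(C)C)[C@@H]3[C@@H](OC(=O)c4ccccc4)C2 | intermediate
21 | 4,11-dihydroxy-8-methyl-9-(methylsulfonyloxy)-4-(propan-2-yl)tricyclo[6.2.1.0(1,5)]undecan-6-yl benzoate (C2 mesylate endo, anti to the C14 bridge) | C[C@]12[C@@H](OS(C)(=O)=O)C[C@@]3([C@H]1O)CC[C@@](O)(C(C)C)[C@@H]3[C@@H](OC(=O)c4ccccc4)C2 | intermediate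
22 | (3R,3aS,4S,8aS)-8a-formyl-3-hydroxy-6-methyl-3-(propan-2-yl)-1,2,3,3a,4,5,8,8a-octahydroazulen-4-yl benzoate | CC1=CC[C@@]2(C=O)CC[C@@](O)(C(C)C)[C@@H]2[C@@H](OC(=O)c3ccccc3)C1 | intermediate
23 | (3R,3aS,4S,8aS)-8a-(hydrazinylidenemethyl)-6-methyl-3-(propan-2-yl)-1,2,3,3a,4,5,8,8a-octahydroazulene-3,4-diol | CC1=CC[C@@]2(C=NN)CC[C@@](O)(C(C)C)[C@@H]2[C@@H](O)C1 | intermediate (not isolated)
24 | (3R,3aS,4S,8aR)-6,8a-dimethyl-3-(propan-2-yl)-1,2,3,3a,4,5,8,8a-octahydroazulene-3,4-diol | CC1=CC[C@@]2(C)CC[C@@](O)(C(C)C)[C@@H]2[C@@H](O)C1 | intermediate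
25 | 2-(acetyloxy)benzoyl chloride | CC(=O)Oc1ccccc1C(Cl)=O | starting material
26 | (3R,3aS,4S,8aR)-3-hydroxy-6,8a-dimethyl-3-(propan-2-yl)-1,2,3,3a,4,5,8,8a-octahydroazulen-4-yl 2-(acetyloxy)benzoate | CC1=CC[C@@]2(C)CC[C@@](O)(C(C)C)[C@@H]2[C@@H](OC(=O)c3ccccc3OC(C)=O)C1 | intermediate
27 | (3R,3aS,4S,8aR)-3-hydroxy-6,8a-dimethyl-3-(propan-2-yl)-1,2,3,3a,4,5,8,8a-octahydroazulen-4-yl 2-hydroxybenzoate | CC1=CC[C@@]2(C)CC[C@@](O)(C(C)C)[C@@H]2[C@@H](OC(=O)c3ccccc3O)C1 | target

Total step count: 16 (including the resolution, step 4).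
Longest linear sequence: 15 steps (steps 1 and 3–16, from 1); step 2 is a one-step side branch.

Steps most likely to fail

Step 3. The cycloaddition may be too slow at the fully substituted β-carbon, so that Lewis-acid-induced decomposition of the silyl dienol ether, loss of silanol from the adduct or migration of the allyl double bond into conjugation take over. The fallback sets out from 1 and comes back at 7. Bromination of 1 with N-bromosuccinimide should give 2-bromo-3-ethoxycyclopent-2-en-1-one F1. Addition of 2 and acid hydrolysis as in step 1 would give 3-allyl-2-bromocyclopent-2-en-1-one F2, an α-halo enone and as such a markedly better dienophile than the parent enone. Its cycloaddition with 6 (Me2AlCl, CH2Cl2, −40 °C) should give the racemic C8-bromo cycloadduct F3. Radical debromination (Bu3SnH, AIBN, toluene, 80 °C) would then deliver the cis-fused ketone 7, which enters step 4.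

Step 7. Hydrogen abstraction in the ene step may occur at the C1 methyl group or in the allyl side chain instead of at the hindered neopentyl C14 methylene, and over-oxidation may follow. The fallback sets out from 11 and comes back at 14, so it also replaces step 6. MnO2 oxidation of the allylic alcohol would give the C9 enone F4, whose ring γ-methylene is C14. γ-Oxidation of this enone in the manner of the isophorone to ketoisophorone conversion (Rh2(cap)4 cat., t-BuOOH, CH2Cl2) should give the ene-dione F5. Hydroxyl-directed reduction with Me4NBH(OAc)3 (Evans–Saksena conditions; hydride delivered from the C7 oxygen to the less hindered C9 carbonyl) would give the C9 hydroxy enone F6 with the C9 oxygen cis to H8. Benzoylation (BzCl, pyridine, DMAP) then returns to 14.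

Step 9. The copper hydride may reduce the aldehyde before the enone, or the strained aldolate may revert by retro-aldol cleavage so that open-chain reduction products form. The fallback sets out from 14 and comes back at 18. Conjugate reduction with LiBH(s-Bu)3 at −78 °C would give the saturated C14 ketone F7 as C1 epimers. Ozonolysis as in step 8 would give the keto aldehyde F8. Acid-catalysed aldol cyclisation through the enol (p-TsOH, benzene, rt), under thermodynamic control, should then close the C1–C2 bond to 18 or its C2 epimer, both of which step 10 oxidises to 19.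

Further compounds
F1 | step 3 | 2-bromo-3-ethoxycyclopent-2-en-1-one | CCOC1=C(Br)C(=O)CC1
F2 | step 3 | 3-allyl-2-bromocyclopent-2-en-1-one | C=CCC1=C(Br)C(=O)CC1
F3 | step 3 | racemic (3aR*,7R*,7aR*)-3a-allyl-7a-bromo-7-(tert-butyldimethylsilyloxy)-5-methyl-2,3,3a,4,7,7a-hexahydro-1H-inden-1-one | C=CC[C@]12CC(C)=C[C@@H](O[Si](C)(C)C(C)(C)C)[C@@]1(Br)C(=O)CC2.C=CC[C@@]12CC(C)=C[C@H](O[Si](C)(C)C(C)(C)C)[C@]1(Br)C(=O)CC2
F4 | step 7 | C9 enone from 11: 3a-allyl-1-hydroxy-5-methyl-1-(propan-2-yl)-1,2,3,3a,4,7a-hexahydro-7H-inden-7-one (configuration of 11 at C4; C7; C8) | C=CC[C@]12CC(C)=CC(=O)[C@H]1[C@](O)(C(C)C)CC2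
F5 | step 7 | ene-dione: 3a-allyl-1-hydroxy-5-methyl-1-(propan-2-yl)-1,2,3,3a-tetrahydro-7aH-indene-4,7-dione (configuration of 11 at C4; C7; C8) | C=CC[C@]12C(=O)C(C)=CC(=O)[C@H]1[C@](O)(C(C)C)CC2
F6 | step 7 | C9 hydroxy enone: debenzoylated 14 (C9 hydroxyl cis to H8) | C=CC[C@]12C(=O)C(C)=C[C@H](O)[C@H]1[C@](O)(C(C)C)CC2
F7 | step 9 | 5,6-dihydro derivative of 14 (saturated C14 ketone; both C1 epimers) | C=CC[C@]12C(=O)C(C)C[C@H](OC(=O)c3ccccc3)[C@H]1[C@](O)(C(C)C)CC2
F8 | step 9 | 5,6-dihydro derivative of 16 (saturated keto aldehyde; both C1 epimers) | O=CC[C@]12C(=O)C(C)C[C@H](OC(=O)c3ccccc3)[C@H]1[C@](O)(C(C)C)CC2
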